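The target is cut in its 7‑O‑methylated flavone unit (ring A, pyranone ring C, ring B = C1'–C6') at O1–C8a and C4–C4a. Ring A holds O1 and the C4 acyl carbon on adjacent carbons (C8a, C4a) with a further oxygen at C5. This is the contiguous pattern that 3,5‑dimethoxybenzyne takes on when it inserts into a carboxylic acid C–O bond. In one operation a ring‑B (E)‑cinnamic acid, which already bears the tri‑O‑benzylated apigenin unit (rings D, E, F) through C2'–C8'', becomes the 2'‑hydroxychalcone with both bonds in place. Iodine‑mediated ring closure and boron trichloride ether cleavage then give the target.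

Key step: step 8

Locants: unprimed atoms (O1, C2–C8a) belong to rings A and C, primed atoms to ring B, double‑primed atoms to the apigenin unit (ring D benzo, ring E pyranone), triple‑primed atoms to ring F.
Assumption: the target has no stereocentre; the hindered C2'–C8'' axis is not specified and is treated as stereochemically undefined (racemic if rotation is slow).

Step 1
Reactants: 1 apigenin
Product: 2 5,7-bis(benzyloxy)-2-[4-(benzyloxy)phenyl]-4H-chromen-4-one (tri-O-benzylapigenin)
Conditions: BnBr (4 equiv), K2CO3, DMF, 80 °C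
Reagents that add atoms: benzyl bromide, BrCc1ccccc1
Why: Williamson ether synthesis; the two free phenols alkylate readily and the chelated 5''-OH follows with excess halide and heat, so that no acidic O–H other than the later carboxylic acid can meet the aryne.

Step 2
Reactants: 2 tri-O-benzylapigenin
Product: 3 5,7-bis(benzyloxy)-2-[4-(benzyloxy)phenyl]-8-iodo-4H-chromen-4-one
Conditions: NIS (1.1 equiv), TFA (cat.), CH2Cl2, 0 °C → rt, dark
Reagents that add atoms: N-iodosuccinimide, O=C1CCC(=O)N1I
Why: Electrophilic aromatic iodination; in 5-O-alkylated 5,7-dioxygenated flavones ring D reacts at C8'', which lies between O1'' and one benzyloxy group, in preference to C6'', which is flanked by two benzyloxy groups, and ring F is far less activated.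

Step 3
Reactants: 3 8-iodo-tri-O-benzylapigenin; 4 (2-formyl-5-methoxyphenyl)boronic acid
Product: 5 2-{5,7-bis(benzyloxy)-2-[4-(benzyloxy)phenyl]-4-oxo-4H-chromen-8-yl}-4-methoxybenzaldehyde
Conditions: 4 (2 equiv), Pd(OAc)2 (5 mol %), SPhos (10 mol %), K3PO4, toluene/H2O, 90 °C
Reagents that add atoms: none
Why: Suzuki–Miyaura coupling; the bulky dialkylbiarylphosphine on zerovalent palladium allows insertion into the hindered C8''–I bond and fast transmetalation, so that coupling should outrun protodeboronation of the ortho-formyl boronic acid, which is used in excess.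

Step 4
Reactants: 5 biaryl aldehyde
Product: 7 (E)-3-(2-{5,7-bis(benzyloxy)-2-[4-(benzyloxy)phenyl]-4-oxo-4H-chromen-8-yl}-4-methoxyphenyl)prop-2-enoic acid, via arylidenemalonic acid 6 (not isolated)
Conditions: malonic acid (3 equiv), pyridine, piperidine (cat.), 90 °C
Reagents that add atoms: malonic acid, OC(=O)CC(=O)O
Why: Knoevenagel condensation in the Doebner modification; the arylidenemalonic acid loses CO2 in hot pyridine to give the conjugated acid as the thermodynamically preferred (E)-isomer, and the flavone and benzyl ethers are inert to this weakly basic medium.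

Step 5
Reactants: 8 3,5-dimethoxyphenol
Product: 9 3,5-dimethoxyphenyl N-isopropylcarbamate
Conditions: i-PrNCO (1.5 equiv), Et3N (cat.), CH2Cl2, rt
Reagents that add atoms: isopropyl isocyanate, CC(C)N=C=O
Why: Addition of a phenol to an isocyanate gives the O-aryl N-monoalkyl carbamate, a strong ortho-directing group that can later be removed under mild base.

Step 6
Reactants: 9 3,5-dimethoxyphenyl N-isopropylcarbamate
Product: 13 3,5-dimethoxy-2-(trimethylsilyl)phenyl N-isopropylcarbamate, via N-silyl carbamate 10 (not isolated), via ortho-lithiated N-silyl carbamate 11 (not isolated), via N-silyl C-silyl carbamate 12 (not isolated)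
Conditions: TBSOTf, TMEDA, Et2O, 0 °C → rt; n-BuLi, TMEDA, −78 °C; TMSCl, −78 °C → rt; aq. NaHSO4
Reagents that add atoms: chlorotrimethylsilane, C[Si](C)(C)Cl
Why: Directed ortho-metalation of the carbamate after in situ N-silylation; carbamate and neighbouring methoxy group cooperate to place lithium at C2 between them (C4, between two weaker methoxy directors, should not compete), TMSCl traps the aryllithium and the N–Si bond is hydrolysed on work-up.

Step 7
Reactants: 13 3,5-dimethoxy-2-(trimethylsilyl)phenyl N-isopropylcarbamate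
Product: 15 3,5-dimethoxy-2-(trimethylsilyl)phenyl trifluoromethanesulfonate, via 3,5-dimethoxy-2-(trimethylsilyl)phenol 14 (not isolated)
Conditions: DBU (1.5 equiv), Et2NH (1.2 equiv), MeCN, 40 °C; then PhNTf2 (1.5 equiv), rt
Reagents that add atoms: N-phenylbis(trifluoromethanesulfonimide), O=S(=O)(N(c1ccccc1)S(=O)(=O)C(F)(F)F)C(F)(F)F
Why: Base-induced E1cB loss of isopropyl isocyanate (trapped by Et2NH as a urea) frees the phenoxide, which is sulfonylated in the same flask by PhNTf2; the mild, non-acidic conditions should spare the electron-rich aryl–silicon bond.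

Step 8
Reactants: 7 ring-B (E)-cinnamic acid carrying the tri-O-benzyl apigenin unit; 15 3,5-dimethoxy-2-(trimethylsilyl)phenyl trifluoromethanesulfonate
Product: 17 (E)-3-(2-{5,7-bis(benzyloxy)-2-[4-(benzyloxy)phenyl]-4-oxo-4H-chromen-8-yl}-4-methoxyphenyl)-1-(2-hydroxy-4,6-dimethoxyphenyl)prop-2-en-1-one, via 3,5-dimethoxybenzyne 16 (not isolated)
Conditions: 15 (1.5 equiv), CsF (4 equiv), THF, 125 °C, sealed tube; dilute HCl work-up
Reagents that add atoms: none
Why: Fluoride attacks silicon in 15 and expels triflate to give aryne 16; the carboxylate formed from 7 and CsF adds through oxygen to the aryne carbon remote from the flanking methoxy group, and the resulting aryl anion attacks the neighbouring ester carbonyl through a four-membered alkoxide that opens to the ortho-acylphenoxide, so O1–C8a and C4–C4a form together. This is the known insertion of arynes into the C–O bond of carboxylic acids to give ortho-hydroxyaryl ketones, which has been run with α,β-unsaturated acids. No ring is closed and no stereocentre is created; the (E)-alkene of 7 is carried through unchanged. The step needs oxygen at C8a and the acyl group at C4a beside the C5 oxygen, and this is secured by the methoxy group next to the triple bond, which distorts the aryne and stabilises the developing carbanion inductively, so the nucleophile enters at the distal carbon. It also needs carbonyl attack to win over protonation of the aryl anion and over conjugate addition to Cβ; hot THF, which offers no acidic C–H, and the short reach of the in-plane carbanion to the ester carbonyl favour the acyl shift. Full benzylation of the apigenin unit leaves the carboxylic acid as the only O–H partner for the aryne.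

Step 9
Reactants: 17 2'-hydroxy-4',6'-dimethoxychalcone
Product: 20 5,7-bis(benzyloxy)-2-[4-(benzyloxy)phenyl]-8-[2-(5,7-dimethoxy-4-oxo-4H-chromen-2-yl)-5-methoxyphenyl]-4H-chromen-4-one, via flavanone 18 (not isolated), via 3-iodoflavanone 19 (not isolated)
Conditions: I2 (10 mol %), DMSO, 120 °C
Reagents that add atoms: none
Why: Iodine-catalysed oxidative cyclisation of a 2'-hydroxychalcone; 6-endo oxa-Michael closure of ring C, iodination at C3 and loss of HI give the flavone while DMSO reoxidises iodide, and any flavanone already formed under the basic conditions of step 8 converges on the same product.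

Step 10
Reactants: 20 protected biflavone
Product: 21 8-[2-(5-hydroxy-7-methoxy-4-oxo-4H-chromen-2-yl)-5-methoxyphenyl]-5,7-dihydroxy-2-(4-hydroxyphenyl)-4H-chromen-4-one (target, CNP0329977.0)
Conditions: BCl3 (1 M in CH2Cl2, 8 equiv), pentamethylbenzene (9 equiv), CH2Cl2, −78 °C → rt; MeOH, then H2O
Reagents that add atoms: none
Why: Lewis acid ether cleavage; BCl3 removes the three benzyl ethers (pentamethylbenzene traps the benzyl cation) and, through chelation to the C4 carbonyl, only the peri 5-O-methyl ether of ring A, so the unchelated methyl ethers at C7 and C4' should survive.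

Compound list
1 | apigenin, 5,7-dihydroxy-2-(4-hydroxyphenyl)-4H-chromen-4-one | O=c1cc(-c2ccc(O)cc2)oc2cc(O)cc(O)c12 | starting material
2 | 5,7-bis(benzyloxy)-2-[4-(benzyloxy)phenyl]-4H-chromen-4-one | O=c1cc(-c2ccc(OCc3ccccc3)cc2)oc2cc(OCc3ccccc3)cc(OCc3ccccc3)c12 | intermediate
3 | 5,7-bis(benzyloxy)-2-[4-(benzyloxy)phenyl]-8-iodo-4H-chromen-4-one | O=c1cc(-c2ccc(OCc3ccccc3)cc2)oc2c(I)c(OCc3ccccc3)cc(OCc3ccccc3)c12 | intermediate
4 | (2-formyl-5-methoxyphenyl)boronic acid | COc1ccc(C=O)c(B(O)O)c1 | starting material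
5 | 2-{5,7-bis(benzyloxy)-2-[4-(benzyloxy)phenyl]-4-oxo-4H-chromen-8-yl}-4-methoxybenzaldehyde | COc1ccc(C=O)c(-c2c(OCc3ccccc3)cc(OCc3ccccc3)c3c(=O)cc(-c4ccc(OCc5ccccc5)cc4)oc23)c1 | intermediate
6 | 2-[(2-{5,7-bis(benzyloxy)-2-[4-(benzyloxy)phenyl]-4-oxo-4H-chromen-8-yl}-4-methoxyphenyl)methylidene]propanedioic acid (formed in the flask) | COc1ccc(C=C(C(=O)O)C(=O)O)c(-c2c(OCc3ccccc3)cc(OCc3ccccc3)c3c(=O)cc(-c4ccc(OCc5ccccc5)cc4)oc23)c1 | intermediate
7 | (E)-3-(2-{5,7-bis(benzyloxy)-2-[4-(benzyloxy)phenyl]-4-oxo-4H-chromen-8-yl}-4-methoxyphenyl)prop-2-enoic acid | COc1ccc(/C=C/C(=O)O)c(-c2c(OCc3ccccc3)cc(OCc3ccccc3)c3c(=O)cc(-c4ccc(OCc5ccccc5)cc4)oc23)c1 | intermediate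
8 | 3,5-dimethoxyphenol | COc1cc(O)cc(OC)c1 | starting material
9 | 3,5-dimethoxyphenyl N-isopropylcarbamate | CC(C)NC(=O)Oc1cc(OC)cc(OC)c1 | intermediate
10 | 3,5-dimethoxyphenyl N-(tert-butyldimethylsilyl)-N-isopropylcarbamate (formed in the flask) | CC(C)N(C(=O)Oc1cc(OC)cc(OC)c1)[Si](C)(C)C(C)(C)C | intermediate
11 | 2-lithio-3,5-dimethoxyphenyl N-(tert-butyldimethylsilyl)-N-isopropylcarbamate (formed in the flask) | [Li]c1c(OC)cc(OC)cc1OC(=O)N(C(C)C)[Si](C)(C)C(C)(C)C | intermediate
12 | 3,5-dimethoxy-2-(trimethylsilyl)phenyl N-(tert-butyldimethylsilyl)-N-isopropylcarbamate (formed in the flask) | COc1cc(OC)c([Si](C)(C)C)c(OC(=O)N(C(C)C)[Si](C)(C)C(C)(C)C)c1 | intermediate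
13 | 3,5-dimethoxy-2-(trimethylsilyl)phenyl N-isopropylcarbamate | COc1cc(OC)c([Si](C)(C)C)c(OC(=O)NC(C)C)c1 | intermediate
14 | 3,5-dimethoxy-2-(trimethylsilyl)phenol (formed in the flask as its DBU salt) | COc1cc(OC)c([Si](C)(C)C)c(O)c1 | intermediate
15 | 3,5-dimethoxy-2-(trimethylsilyl)phenyl trifluoromethanesulfonate | COc1cc(OC)c([Si](C)(C)C)c(OS(=O)(=O)C(F)(F)F)c1 | intermediate
16 | 3,5-dimethoxybenzyne, 1,2-didehydro-3,5-dimethoxybenzene (formed in the flask) | COC1=CC(OC)=CC#C1 | intermediate
17 | (E)-3-(2-{5,7-bis(benzyloxy)-2-[4-(benzyloxy)phenyl]-4-oxo-4H-chromen-8-yl}-4-methoxyphenyl)-1-(2-hydroxy-4,6-dimethoxyphenyl)prop-2-en-1-one | COc1ccc(/C=C/C(=O)c2c(O)cc(OC)cc2OC)c(-c2c(OCc3ccccc3)cc(OCc3ccccc3)c3c(=O)cc(-c4ccc(OCc5ccccc5)cc4)oc23)c1 | intermediate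
18 | racemic 2-(2-{5,7-bis(benzyloxy)-2-[4-(benzyloxy)phenyl]-4-oxo-4H-chromen-8-yl}-4-methoxyphenyl)-5,7-dimethoxy-2,3-dihydro-4H-chromen-4-one (formed in the flask) | COc1ccc(C2CC(=O)c3c(OC)cc(OC)cc3O2)c(-c2c(OCc3ccccc3)cc(OCc3ccccc3)c3c(=O)cc(-c4ccc(OCc5ccccc5)cc4)oc23)c1 | intermediate
19 | 3-iodo derivative of flavanone 18, racemic mixture of diastereomers (formed in the flask) | COc1ccc(C2Oc3cc(OC)cc(OC)c3C(=O)C2I)c(-c2c(OCc3ccccc3)cc(OCc3ccccc3)c3c(=O)cc(-c4ccc(OCc5ccccc5)cc4)oc23)c1 | intermediate
20 | 5,7-bis(benzyloxy)-2-[4-(benzyloxy)phenyl]-8-[2-(5,7-dimethoxy-4-oxo-4H-chromen-2-yl)-5-methoxyphenyl]-4H-chromen-4-one | COc1ccc(-c2cc(=O)c3c(OC)cc(OC)cc3o2)c(-c2c(OCc3ccccc3)cc(OCc3ccccc3)c3c(=O)cc(-c4ccc(OCc5ccccc5)cc4)oc23)c1 | intermediate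
21 | 8-[2-(5-hydroxy-7-methoxy-4-oxo-4H-chromen-2-yl)-5-methoxyphenyl]-5,7-dihydroxy-2-(4-hydroxyphenyl)-4H-chromen-4-one | COc1ccc(-c2cc(=O)c3c(O)cc(OC)cc3o2)c(-c2c(O)cc(O)c3c(=O)cc(-c4ccc(O)cc4)oc23)c1 | target

Total steps: 10. Longest linear sequence: 7 steps (1, 2, 3, 4, 8, 9, 10) from apigenin; the aryne precursor branch (5, 6, 7) joins at step 8.

Steps most likely to fail

Step 8 (aryne insertion). After the carboxylate has added to the aryne, protonation of the aryl anion may outpace the acyl shift and stop at the aryl ester, and the product phenoxide may be arylated by a second aryne. The fallback sets out from aldehyde 5 and condenses it with purchased 1-(2-hydroxy-4,6-dimethoxyphenyl)ethanone under Claisen–Schmidt conditions (KOH, EtOH/THF, rt). Dehydration of the aldol should give chalcone 17 directly, so the route is rejoined at 17 and no compound outside the list is made (F0).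

Step 3 (hindered Suzuki–Miyaura coupling). Protodeboronation of the ortho-formyl boronic acid and slow oxidative addition at the doubly ortho-substituted C8''–I bond could starve the coupling. The fallback reverses the polarity. From iodide 3, Miyaura borylation (B2pin2, PdCl2(dppf), KOAc, dioxane, 90 °C) should give 5,7-bis(benzyloxy)-2-[4-(benzyloxy)phenyl]-8-(4,4,5,5-tetramethyl-1,3,2-dioxaborolan-2-yl)-4H-chromen-4-one F1. This is coupled with purchased 2-bromo-4-methoxybenzaldehyde (Pd(OAc)2, SPhos, K3PO4, toluene/H2O, 90 °C) to rejoin the route at aldehyde 5.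

Step 10 (fourfold ether cleavage). One of the four ethers may resist cleavage, benzyl cations may alkylate the electron-rich rings, or an unchelated methyl ether may be lost on prolonged exposure. The fallback separates the two tasks. From 20, hydrogenolysis (H2, Pd/C, THF/MeOH, rt) should remove the three benzyl groups and give 8-[2-(5,7-dimethoxy-4-oxo-4H-chromen-2-yl)-5-methoxyphenyl]-5,7-dihydroxy-2-(4-hydroxyphenyl)-4H-chromen-4-one F2. The peri methyl ether alone is then cleaved with AlCl3 in MeCN at 60 °C through the aluminium chelate between the C4 carbonyl and the C5 oxygen, arriving at target 21.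

Further compounds
F0 | step 8 | none | none
F1 | step 3 | 5,7-bis(benzyloxy)-2-[4-(benzyloxy)phenyl]-8-(4,4,5,5-tetramethyl-1,3,2-dioxaborolan-2-yl)-4H-chromen-4-one | O=c1cc(-c2ccc(OCc3ccccc3)cc2)oc2c(B3OC(C)(C)C(C)(C)O3)c(OCc3ccccc3)cc(OCc3ccccc3)c12
F2 | step 10 | 8-[2-(5,7-dimethoxy-4-oxo-4H-chromen-2-yl)-5-methoxyphenyl]-5,7-dihydroxy-2-(4-hydroxyphenyl)-4H-chromen-4-one | COc1ccc(-c2cc(=O)c3c(OC)cc(OC)cc3o2)c(-c2c(O)cc(O)c3c(=O)cc(-c4ccc(O)cc4)oc23)c1
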